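Q is what we want from the oak flask: L turned by J under the catalyst D, followed for 4.0 d. The question now is what to do next.

the same everywhere: L 0.20 M; D 0.1 mol%
- oak: J 4 equiv; the very flask that is asked about, followed so far
- flask: J 4.00 equiv; time 4.0 d
oak run (percent of the L charged)

| time / h | Q / % | L / % |
|---|---|---|
| 8.00 | 43 | 59 |
| 25.0 | 62 | 40 |
| 40.0 | 67 | 34 |
| 72.0 | 74 | 24 |
| 96.0 | 81 | 20 |

(standard deviation of a reading: 1.5 percentage points)
- summer: at 4.0 d take out 90 % of the Q then present, then wait 30 h
- dawn: at 4.0 d add D, 100 % of the amount charged, then wait 30 h
- dusk: change nothing and wait 30 h more
- winter: at 4.0 d add J, 100 % of the amount charged, then wait 30 h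
* Q, in percent of the L first charged, at 4.0 d
* the option that brings most further Q ("none" if no option brings more than 2 percentage points) (summer / dawn / dusk / winter / none)
* Q present, with what was taken out counted in, in percent of the L first charged, after dusk
* Q present, with what was taken out counted in, in percent of the L first charged, after winter
- what is taken out of Q is counted as made
- the numbers in the tables scatter with a standard deviation of 1.5 percentage points
- additions bring no volume worth counting

At the last reading Q stands at 81 %, give or take 1.5 percentage points, and Q plus L comes to 101 %, so L goes to Q with no visible loss. But two numbers do not go together. The first 8.00 h brought 43 %, the last 24.0 h brought 7 points, so the hourly gain fell by a factor of 18.4. Yet L, counted even from its full charge, fell by a factor of 5.00, which is less. We read the remaining factor of 3.69 as lost strength of the catalyst, by death or by inhibition, and leave open which.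

So we reckon in what a dose delivers. Our yardstick is B = 0.162 M, the dose yield: the molar Q that one charge of D has made by 4.0 d, as read from the last reading with its scatter. L still present is 0.0400 M, while the same dose made 0.124 M in its first 25.0 h, more than that. This is the crossing: with a fresh dose we expect L to become the limiting reagent. We choose dawn.

The forecast, which saw “a catalyst dying roughly hyperbolically”, gave 80.5 % at 4.0 d, chose dawn, and put dusk at 83.5 % and winter at 85 %.

The flask gives 79.3 %. Dawn is best with 20 points, against 3.5 points for dusk, 3.5 points for summer and 4.2 points for winter; dusk ends at 82.8 %, winter at 83.5 %.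

    J + D ⇌ Z (K = 0.370 M⁻¹, k = 46.0 M⁻¹ min⁻¹)
    Z ⇌ E (K = 11.0, k = 32.0 min⁻¹)
    L + E → G (k = 68.0 M⁻¹ min⁻¹)
    G → D + Q (k = 730 min⁻¹)
    2 Z → X (k = 2500 M⁻¹ min⁻¹)

The dawn gain of 20 points stands against 21 % of L left, so in the dawn flask L has become the limit, as B set against the 0.0414 M of L left led us to expect. Part of why dawn pays is the turning of two Z into X: at 96.0 h X holds 98.3 % of the catalyst charged, and with that step struck out the dawn gain falls to 0 points. In the neighbour flask with 0.34 M of L, equivalents and loading held, so that D grows with L, B kept as the same molar Q gives 47.6 % of that L. That flask gives 48.0 %.

Readings and results are calculated on assumed constants; noise was put on by code.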